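At late times side product is still there, its step having no way back, so I counted half-lives at the point where that loss is made.

    starting material + partner ⇌ intermediate (K1 = 300 /M, k1 = 3100 /M/s)
    starting material ⇌ dormant form (K2 = 16, k2 = 0.30 /s)
    intermediate → target (k3 = 2.9 /s)
    starting material + intermediate → side product (k4 = 2900 /M/s)

all flasks: partner 1.80 mM

|  | starting material | time | remark |
|---|---|---|---|
| Saturday's | 0.0010 M | 5.0 s | a tube with plug flow, the mixed feed as stated, residence time 5.0 s |
| Tuesday's | 0.0010 M | 5.0 s | a closed flask charged with all of it at once and left for 5.0 s |
| Monday's | 0.0010 M |  | a single well-mixed tank run continuously and read at steady state, 5.0 s in it on average |
| Sunday's | 0.0010 M (fed, over 4.00 s) | 5.0 s | all but starting material at the start; starting material goes in evenly over 4.00 s, the run ends at 5.0 s |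

- percentages count the starting material that a species holds: one side product counts as two
- the stated concentrations are those of everything mixed, before any reaction; amounts are the same in each set-up
- the feed brings no volume worth counting
- run time (Saturday's): 5.0 s

1. the set-up with the highest amount of target at the outlet or at the end, in percent of the starting material put in ("none" if the first two lie within 2 percentage points) (Saturday's / Tuesday's / Monday's / Sunday's / none)
2. amount of target at the outlet or at the end, in percent of the starting material put in, Saturday's
3. amount of target at the outlet or at the end, in percent of the starting material put in, Tuesday's
4. amount of target at the outlet or at the end, in percent of the starting material put in, Monday's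
5. amount of target at the outlet or at the end, in percent of the starting material put in, Sunday's

In Saturday's, as charged, an intermediate goes to target with a half-life of 0.239 s and to side product with one of 0.24 s, so the two exits are about equal. The ratio of their rate constants, taken against the charge, gives 1.00, the even-odds fraction: the fraction of the charge, held as free starting material, at which an intermediate is equally likely to take either exit. This fraction divided by the free fraction gives the odds for target, a selectivity factor.

For the continuous or dosed runs, I set feed against capture, with partner held at its charge. Capture is the forward step of intermediate formation, times the share of intermediates that move on rather than return, plus the step to dormant form. My table reads: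

- Saturday's and Tuesday's, at the start: free fraction 1, odds 1.00
- Sunday's, during dosing: free fraction 0.164, odds 6.10
- Monday's: free fraction 0.112, odds 8.93

The first row starts at even odds, and I took the tube and the closed flask as one row. The next two rows stand well above it, so I expected the heaviest loss to side product in Saturday's and Tuesday's. The odds do not say how much has reached target by the end, so my reckoning stopped there.

The forecast gave 49.5% for Saturday's and 49.5% for Tuesday's, 51.3% for Monday's and 57.5% for Sunday's. It chose Sunday's, holding that “slow feeding keeps free starting material low”.

The simulation gave 49.8%, 49.8%, 51.3% and 57.8% in that order, so Sunday's led by 6.5 percentage points, and each value lay inside the forecast's range.

Sunday's fell short of the whole charge mainly through the return of intermediate to starting material and partner: the same run without that return gave 83.9% against 57.8%. Sunday's free fraction peaked at a reading of 0.176, below the even-odds fraction of 1.00, and side product in Sunday's held 15.9% at 5.00 s, half of Tuesday's 33.1%. In the neighbour flask, Tuesday's with 0.0040 M of starting material, the even-odds fraction is 0.250 of its charge, yet it starts with the whole charge free, and it ended with target at 15.9% against side product at 55.1%.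

(The numbers were chosen freely; what happens was integrated by code.)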